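**Plan**

- The target is a 5,5'-disubstituted 2,2'-bithiophene; ring A carries CH2O-C(=O)CH=C(CH3)2 and ring B carries C≡C-CH2-CH2-O-C(=O)CH2CH(CH3)2. Both rings are bought ready-made.
- Retrosynthetic cuts, in order: the thenylic O-acyl bond of the 3-methylbut-2-enoate on ring A; then, together, the ester C-O bond and the C(sp)-CH2 bond of the ring B chain; then the ring B C(sp2)-C(sp) bond.
- Enabling feature: on ring B the ester oxygen lies exactly two sp3 carbons from the triple bond (C≡C-CH2-CH2-O). That is the footprint of an acetylide opening oxirane, and the alkoxide formed in that opening is itself the acyl acceptor for the 3-methylbutanoyl group.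
- Forward order: ring A aldehyde to silyl-protected CH2OH; ring B bromide to ethynyl; one-flask acetylide/oxirane/acyl chloride chain assembly; O-desilylation; the base-sensitive enoate goes on last.
- Stereochemistry: none to set.

Key step: step 5

Remark: the target has no stereocentre and its only C=C bond bears two methyl groups on one carbon, so no stereocontrol is required; oxirane is assumed to be dosed as its commercial THF solution.

**Route**

Step 1
Reactants: 1 5'-bromo-2,2'-bithiophene-5-carbaldehyde
Product: 2 (5'-bromo-2,2'-bithiophen-5-yl)methanol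
Conditions: NaBH4, MeOH/THF, 0 °C
Reagents that add atoms: none
Why: Hydride addition of NaBH4 to the aldehyde (carbonyl reduction) should give the primary thenylic alcohol, the C-Br bond and both thiophenes being inert to borohydride.

Step 2
Reactants: 2 (5'-bromo-2,2'-bithiophen-5-yl)methanol
Product: 3 [(5'-bromo-2,2'-bithiophen-5-yl)methoxy](tert-butyl)diphenylsilane
Conditions: TBDPSCl, imidazole, DMF, 0 °C → rt
Reagents that add atoms: tert-butyl(chloro)diphenylsilane, CC(C)(C)[Si](Cl)(c1ccccc1)c1ccccc1
Why: Imidazole-mediated O-silylation of the unhindered primary alcohol should give a bulky silyl ether that tolerates the carbonate, amine and organolithium conditions ahead and comes off later with fluoride.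

Step 3
Reactants: 3 [(5'-bromo-2,2'-bithiophen-5-yl)methoxy](tert-butyl)diphenylsilane, 4 ethynyltrimethylsilane
Product: 5 tert-butyldiphenyl{[5'-(trimethylsilylethynyl)-2,2'-bithiophen-5-yl]methoxy}silane
Conditions: PdCl2(PPh3)2 (3 mol%), CuI (5 mol%), Et3N/THF, 60 °C
Reagents that add atoms: none
Why: Sonogashira coupling: zerovalent palladium formed in the flask from PdCl2(PPh3)2 should insert into the C-Br bond of ring B, take the alkynyl group from the copper acetylide of 4 and reductively eliminate to the C(sp2)-C(sp) bond, the silyl cap preventing double coupling and the silyl ether on ring A being a spectator.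

Step 4
Reactants: 5 tert-butyldiphenyl{[5'-(trimethylsilylethynyl)-2,2'-bithiophen-5-yl]methoxy}silane
Product: 6 tert-butyl[(5'-ethynyl-2,2'-bithiophen-5-yl)methoxy]diphenylsilane
Conditions: K2CO3 (0.2 equiv), MeOH/THF, rt
Reagents that add atoms: none
Why: Methoxide attack at the unhindered alkynyl silicon followed by protonation of the acetylide (protodesilylation) should free the terminal alkyne, while the far more hindered tert-butyldiphenylsilyl ether is untouched.

Step 5
Reactants: 6 tert-butyl[(5'-ethynyl-2,2'-bithiophen-5-yl)methoxy]diphenylsilane, 7 oxirane, 8 3-methylbutanoyl chloride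
Product: 11 4-[5'-[(tert-butyldiphenylsilyl)oxymethyl]-2,2'-bithiophen-5-yl]but-3-yn-1-yl 3-methylbutanoate, via lithium acetylide 9 (not isolated), via lithium alkoxide 10 (not isolated)
Conditions: n-BuLi (1.0 equiv), THF, −78 °C; DMPU, oxirane (2 equiv, THF solution), −78 °C → rt, sealed flask; N2 purge; then 3-methylbutanoyl chloride (1.5 equiv), 0 °C → rt
Reagents that add atoms: none
Why: n-BuLi removes the sp C-H of 6 to give acetylide 9, whose carbanion opens oxirane by SN2 attack at a CH2 group (new C(sp)-CH2 bond) to leave lithium alkoxide 10, and this oxygen then attacks acyl chloride 8 by addition-elimination (new ester C-O bond). The closest known reaction types are the alkylation of lithium acetylides with oxirane in THF containing a dipolar aprotic cosolvent and the in-flask O-acylation of the lithium alkoxide that such an opening delivers. No ring closes and no stereocentre is formed. DMPU is chosen as activator and a Lewis acid such as BF3·OEt2 is deliberately left out, because a boron-bound oxygen would be a poor acyl acceptor whereas the free lithium alkoxide should be acylated directly. The step needs chemoselective metalation at the alkyne C-H, which is secured by its far higher acidity relative to the beta C-H bonds of the two fully alpha-substituted thiophenes and the thenylic CH2OSi group, and the symmetry of oxirane leaves no regiochemical question. Over-reaction should be limited because lithium alkoxides add to oxirane much more slowly than the acetylide does, the excess oxirane is purged before 8 is added, and the silyl ether is inert to every reagent in the flask.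

Step 6
Reactants: 11 4-[5'-[(tert-butyldiphenylsilyl)oxymethyl]-2,2'-bithiophen-5-yl]but-3-yn-1-yl 3-methylbutanoate
Product: 12 4-[5'-(hydroxymethyl)-2,2'-bithiophen-5-yl]but-3-yn-1-yl 3-methylbutanoate
Conditions: TBAF, AcOH (1:1), THF, 0 °C → rt
Reagents that add atoms: none
Why: Fluoride attacks silicon and the strong Si-F bond drives Si-O cleavage (fluoride desilylation), while the equimolar acetic acid protonates the thenylic alkoxide as it forms, so the isovalerate should not be transesterified and the alkyne should not isomerise.

Step 7
Reactants: 12 4-[5'-(hydroxymethyl)-2,2'-bithiophen-5-yl]but-3-yn-1-yl 3-methylbutanoate, 13 3-methylbut-2-enoyl chloride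
Product: 14 [5'-[4-(3-methylbutanoyloxy)but-1-yn-1-yl]-2,2'-bithiophen-5-yl]methyl 3-methylbut-2-enoate (CNP0114739.0)
Conditions: pyridine, CH2Cl2, 0 °C
Reagents that add atoms: none
Why: Nucleophilic acyl substitution of the acyl chloride by the primary thenylic alcohol with pyridine as HCl scavenger (O-acylation); the weak base and low temperature should disfavour gamma-deprotonation to a vinylketene, so the double bond stays conjugated, and the homopropargylic isovalerate and the alkyne are spectators.

**Compound list**

1 | 5'-bromo-2,2'-bithiophene-5-carbaldehyde | O=Cc1ccc(-c2ccc(Br)s2)s1 | starting material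
2 | (5'-bromo-2,2'-bithiophen-5-yl)methanol | OCc1ccc(-c2ccc(Br)s2)s1 | intermediate
3 | [(5'-bromo-2,2'-bithiophen-5-yl)methoxy](tert-butyl)diphenylsilane | Brc1ccc(-c2ccc(CO[Si](c3ccccc3)(c3ccccc3)C(C)(C)C)s2)s1 | intermediate
4 | ethynyltrimethylsilane | C#C[Si](C)(C)C | starting material
5 | tert-butyldiphenyl{[5'-(trimethylsilylethynyl)-2,2'-bithiophen-5-yl]methoxy}silane | C[Si](C)(C)C#Cc1ccc(-c2ccc(CO[Si](c3ccccc3)(c3ccccc3)C(C)(C)C)s2)s1 | intermediate
6 | tert-butyl[(5'-ethynyl-2,2'-bithiophen-5-yl)methoxy]diphenylsilane | C#Cc1ccc(-c2ccc(CO[Si](c3ccccc3)(c3ccccc3)C(C)(C)C)s2)s1 | intermediate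
7 | oxirane | C1CO1 | starting material
8 | 3-methylbutanoyl chloride | CC(C)CC(Cl)=O | starting material
9 | lithium {5'-[(tert-butyldiphenylsilyloxy)methyl]-2,2'-bithiophen-5-yl}ethynide (lithium acetylide of 6, not isolated) | [Li]C#Cc1ccc(-c2ccc(CO[Si](c3ccccc3)(c3ccccc3)C(C)(C)C)s2)s1 | intermediate
10 | lithium 4-{5'-[(tert-butyldiphenylsilyloxy)methyl]-2,2'-bithiophen-5-yl}but-3-yn-1-olate (not isolated) | [Li]OCCC#Cc1ccc(-c2ccc(CO[Si](c3ccccc3)(c3ccccc3)C(C)(C)C)s2)s1 | intermediate
11 | 4-[5'-[(tert-butyldiphenylsilyl)oxymethyl]-2,2'-bithiophen-5-yl]but-3-yn-1-yl 3-methylbutanoate | CC(C)CC(=O)OCCC#Cc1ccc(-c2ccc(CO[Si](c3ccccc3)(c3ccccc3)C(C)(C)C)s2)s1 | intermediate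
12 | 4-[5'-(hydroxymethyl)-2,2'-bithiophen-5-yl]but-3-yn-1-yl 3-methylbutanoate | CC(C)CC(=O)OCCC#Cc1ccc(-c2ccc(CO)s2)s1 | intermediate
13 | 3-methylbut-2-enoyl chloride | CC(C)=CC(Cl)=O | starting material
14 | [5'-[4-(3-methylbutanoyloxy)but-1-yn-1-yl]-2,2'-bithiophen-5-yl]methyl 3-methylbut-2-enoate | CC(C)=CC(=O)OCc1ccc(-c2ccc(C#CCCOC(=O)CC(C)C)s2)s1 | target

**Count and risks**

Total step count: 7. Longest linear sequence: 7 steps (1 to 14); 4, 7, 8 and 13 are purchased building blocks.

Steps most likely to fail:

1. Step 5. The opening of oxirane by the aggregated, conjugation-stabilised arylacetylide may stall. Acetylide still present when 8 is added would then be C-acylated to an ynone, and the alkoxide may take up a second oxirane before it is acylated. The fallback sets out from bromide 3 and comes back at 11. But-3-yn-1-ol is esterified with 8 (pyridine, CH2Cl2, 0 °C) to but-3-yn-1-yl 3-methylbutanoate F1. Sonogashira coupling of 3 with F1 (PdCl2(PPh3)2, CuI, Et3N/THF, 60 °C) should then give 11 directly. The four-carbon chain arrives with its ester in place and no organolithium is needed; steps 3 to 5 are bypassed.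

2. Step 7. Gamma-deprotonation of the acyl chloride or its acylpyridinium ion may give a vinylketene, whose capture by the alcohol would move the double bond out of conjugation. HCl may also ionise the electron-rich thenylic C-O bond. The fallback sets out from 12 and comes back at 14. Mitsunobu esterification with 3-methylbut-2-enoic acid (PPh3, DIAD, THF, 0 °C) activates the alcohol as an alkoxyphosphonium ion and lets the carboxylate displace it, so no activated acyl species and no ketene can arise. This path makes no compound outside the list (F0).

3. Step 3. Oxidative addition into the electron-rich bromobithiophene may be slow, and copper-mediated oxidative dimerisation of 4 may compete, leaving bromide that is hard to separate from the coupled product. The fallback sets out from 3 and comes back at 6. Bromine-lithium exchange (n-BuLi, THF, −78 °C) should give {5'-[(tert-butyldiphenylsilyloxy)methyl]-2,2'-bithiophen-5-yl}lithium F2 (not isolated). A DMF quench turns it into 5'-[(tert-butyldiphenylsilyloxy)methyl]-2,2'-bithiophene-5-carbaldehyde F3. Ohira-Bestmann homologation of F3 (dimethyl (1-diazo-2-oxopropyl)phosphonate, K2CO3, MeOH/THF, rt) should give the terminal alkyne 6; steps 3 and 4 are bypassed.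

**Further compounds**

F1 | step 5 | but-3-yn-1-yl 3-methylbutanoate | C#CCCOC(=O)CC(C)C
F0 | step 7 | none | none
F2 | step 3 | {5'-[(tert-butyldiphenylsilyloxy)methyl]-2,2'-bithiophen-5-yl}lithium | [Li]c1ccc(-c2ccc(CO[Si](c3ccccc3)(c3ccccc3)C(C)(C)C)s2)s1
F3 | step 3 | 5'-[(tert-butyldiphenylsilyloxy)methyl]-2,2'-bithiophene-5-carbaldehyde | O=Cc1ccc(-c2ccc(CO[Si](c3ccccc3)(c3ccccc3)C(C)(C)C)s2)s1
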